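**Retrosynthetic overview**
1. Target 20 ⇒ global hydrogenolysis of a perbenzylated, bromine-capped dimer 19 ⇒ C4–C6 bond made by capture of an epiafzelechin C4 cation (quinone-methide equivalent, stored as the 4-methyl ether of a 2,3-cis-leucopelargonidin, 11) by C6 of a C8-capped epigallocatechin digallate 18.
2. Upper unit 11 ⇐ cis-epoxide ⇐ trans-bromohydrin ⇐ (2S)-flav-3-ene 6 ⇐ cis-flavan-4-ol 5 ⇐ chalcone 3. The pyran ring is closed by a chalcone-isomerase-type oxa-Michael addition that is made enantioselective in the same flask by transfer hydrogenation with dynamic kinetic resolution.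
3. Lower unit 18 ⇐ (−)-epigallocatechin 12: temporary B-ring ketal, benzylation, C8 bromine cap, ketal removal, double galloylation at 3-OH and 3'-OH.
4. Ring order: only the upper C-ring is built (step 2). All other rings come with the starting materials.

Assumption: 1, 2, 12 and 17 are bought as catalogue items; B-ring locants are chosen so that the oxygen that finally carries the galloyl group is always called 3'.

**Step 1**
Reactants: 1 2'-hydroxy-4',6'-bis(benzyloxy)acetophenone; 2 4-(benzyloxy)benzaldehyde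
Product: 3 (E)-1-[2-hydroxy-4,6-bis(benzyloxy)phenyl]-3-[4-(benzyloxy)phenyl]prop-2-en-1-one
Conditions: KOH (50 % aq), EtOH/THF, rt, 48 h
Reagents that add atoms: none
Why: Claisen–Schmidt aldol condensation of the methyl ketone with a non-enolisable aldehyde gives the (E)-enone under thermodynamic control and leaves the chelated 2'-OH free for the ring closure; no stereocentre is formed.

**Step 2**
Reactants: 3 tri-O-benzyl naringenin chalcone
Product: 5 (2S,4S)-5,7-bis(benzyloxy)-2-[4-(benzyloxy)phenyl]chroman-4-ol (2,4-cis), via racemic flavanone 4 (not isolated)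
Conditions: DBU (0.3 equiv), MeCN, 50 °C; then RuCl(p-cymene)[(S,S)-TsDPEN] (2 mol %), HCO2H/Et3N (1:2.5), 40 °C
Reagents that add atoms: none
Why: Proposed new method: the amine base closes the pyran ring by a reversible chalcone-isomerase-type 6-endo oxa-Michael addition, so both flavanone enantiomers interconvert through 3, while the (S,S)-Ru hydride reduces only the (2S)-ketone from the face anti to the equatorial 2-aryl group (matched case) to give the 2,4-cis (2S,4S) alcohol, the low standing concentration of 3 keeping enone reduction minor; the closest known reaction type is Noyori–Ikariya asymmetric transfer hydrogenation of 2-substituted chroman-4-ones with dynamic kinetic resolution through retro-oxa-Michael racemisation.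

**Step 3**
Reactants: 5 (2S,4S)-cis-flavan-4-ol
Product: 6 (2S)-5,7-bis(benzyloxy)-2-[4-(benzyloxy)phenyl]-2H-chromene
Conditions: Burgess reagent (1.5 equiv), PhMe, 50 °C, dark
Reagents that add atoms: none
Why: Burgess dehydration (syn-elimination of the sulfamate of an easily ionised benzylic alcohol) under neutral conditions gives the conjugated flav-3-ene without touching C2, whose configuration is retained.

**Step 4**
Reactants: 6 (2S)-flav-3-ene
Product: 9 (2R,3S,4R)-3,6,8-tribromo-5,7-bis(benzyloxy)-2-[4-(benzyloxy)phenyl]chroman-4-ol, via bromohydrin 7 (not isolated), via 8-bromo bromohydrin 8 (not isolated)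
Conditions: NBS (3.2 equiv, portionwise), acetone/H2O (6:1), 0 °C → rt
Reagents that add atoms: N-bromosuccinimide (O=C1CCC(=O)N1Br); water (O)
Why: Halohydrin formation in which Br+ adds to the electron-rich styrenic C3=C4 bond anti to the 2-aryl group and water opens the benzylic C4 anti to bromine (2,3-trans-3,4-trans, C3 and C4 set by substrate control), after which the excess NBS caps the activated A-ring at C8 and then C6 by electrophilic aromatic substitution.

**Step 5**
Reactants: 9 tribromo bromohydrin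
Product: 11 (2R,3R,4S)-6,8-dibromo-5,7-bis(benzyloxy)-2-[4-(benzyloxy)phenyl]-4-methoxychroman-3-ol (2,3-cis-3,4-trans), via cis-epoxide 10 (not isolated)
Conditions: K2CO3 (2 equiv), MeOH/THF (2:1), 0 °C → rt
Reagents that add atoms: methanol (CO)
Why: Intramolecular Williamson displacement of bromide by the C4 alkoxide inverts C3 and puts the epoxide on the face of the 2-aryl group, and this very electron-rich benzylic epoxide is then opened by methanol at C4 anti to the oxygen (SN1-like solvolysis), leaving the 3-OH α (2,3-cis) and a 4β-methoxy leaving group.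

**Step 6**
Reactants: 12 (−)-epigallocatechin
Product: 13 3',4'-O-(diphenylmethylene)-(−)-epigallocatechin
Conditions: Ph2CCl2 (1.3 equiv), Ph2O, 175 °C, 20 min
Reagents that add atoms: dichlorodiphenylmethane (ClC(Cl)(c1ccccc1)c1ccccc1)
Why: Ketalisation of the only vicinal phenol pair (B-ring pyrogallol) forms a five-membered 1,3-benzodioxole and leaves one meta B-ring OH, the A-ring phenols and the 3-OH free; no stereocentre is affected.

**Step 7**
Reactants: 13 B-ring ketal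
Product: 14 5,7,5'-tri-O-benzyl-3',4'-O-(diphenylmethylene)-(−)-epigallocatechin
Conditions: BnBr (3.3 equiv), K2CO3 (4 equiv), DMF, 0 °C → rt
Reagents that add atoms: benzyl bromide (BrCc1ccccc1)
Why: Williamson ether synthesis benzylates the three phenols but not the secondary alcohol, and because the ketal ties up the 4'-oxygen no B-ring quinone methide can form, so C2 does not epimerise.

**Step 8**
Reactants: 14 tribenzyl ketal
Product: 15 8-bromo-5,7,5'-tri-O-benzyl-3',4'-O-(diphenylmethylene)-(−)-epigallocatechin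
Conditions: NBS (1.0 equiv), CH2Cl2, −40 → 0 °C
Reagents that add atoms: N-bromosuccinimide (O=C1CCC(=O)N1Br)
Why: Electrophilic aromatic bromination of 5,7-dialkoxyflavans with NBS is selective for C8 (C6 lies between two benzyloxy groups), which installs the cap that later forces coupling to C6.

**Step 9**
Reactants: 15 8-bromo ketal
Product: 16 8-bromo-5,7,5'-tri-O-benzyl-(−)-epigallocatechin (3-OH, 3'-OH and 4'-OH free)
Conditions: AcOH/H2O (4:1), 90 °C
Reagents that add atoms: none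
Why: Acid-catalysed ketal hydrolysis through the stabilised diphenylmethyl oxocarbenium ion frees the 3',4'-catechol while benzyl ethers, the aryl bromide and both stereocentres survive.

**Step 10**
Reactants: 16 bromo catechol; 17 3,4,5-tris(benzyloxy)benzoic acid
Product: 18 8-bromo-5,7,5'-tri-O-benzyl-(−)-epigallocatechin 3,3'-bis-O-[3,4,5-tris(benzyloxy)benzoate] (4'-OH free)
Conditions: 17 (2.2 equiv), DCC (2.4 equiv), DMAP (0.3 equiv), CH2Cl2, 0 °C → rt
Reagents that add atoms: none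
Why: Steglich esterification acylates the unhindered 3'-phenol and the secondary 3-OH, whereas the 4'-phenol between the 5'-benzyloxy group and the new ester is too hindered (and a 4'-ester can migrate to the less congested 3'-oxygen), so the 3,3'-diester forms with the ring stereocentres untouched.

**Step 11**
Reactants: 11 4β-methoxy electrophile; 18 bromo-capped digallate
Product: 19 6,8-dibromo-5,7,4'-tri-O-benzyl-epiafzelechin-(4β→6)-[8-bromo-5,7,5'-tri-O-benzyl-epigallocatechin 3,3'-bis-O-(tri-O-benzylgallate)]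
Conditions: 11 (1.5 equiv), TMSOTf (0.3 equiv), 4 Å MS, CH2Cl2, −40 → 0 °C
Reagents that add atoms: none
Why: Lewis-acid ionisation of the 4-methoxy group gives the C4 benzylic cation (the quinone-methide-type extension unit of proanthocyanidin assembly), which undergoes Friedel–Crafts attack by the only open nucleophilic carbon, C6 of 18 (halo-capping: C8 of 18 and C6/C8 of 11 are blocked), from the face anti to the axial 3-OH to set the 3,4-trans (4β) centre.

**Step 12**
Reactants: 19 protected dimer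
Product: 20 (−)-epiafzelechin-(4β→6)-(−)-epigallocatechin 3,3'-di-O-gallate (CNP0290965.1)
Conditions: H2 (1 atm), Pd(OH)2/C, NaOAc (3.3 equiv), THF/MeOH (1:1), rt
Reagents that add atoms: none
Why: Palladium-catalysed hydrogenolysis cleaves all twelve benzyl ethers and hydrodebrominates the three aryl bromides, with acetate buffering the HBr so that the acid-labile interflavan bond and the phenolic gallate survive; no stereocentre is touched.

**Compound list**
1 | 1-[2-hydroxy-4,6-bis(benzyloxy)phenyl]ethan-1-one | CC(=O)c1c(O)cc(OCc2ccccc2)cc1OCc1ccccc1 | starting material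
2 | 4-(benzyloxy)benzaldehyde | O=Cc1ccc(OCc2ccccc2)cc1 | starting material
3 | (E)-1-[2-hydroxy-4,6-bis(benzyloxy)phenyl]-3-[4-(benzyloxy)phenyl]prop-2-en-1-one | O=C(/C=C/c1ccc(OCc2ccccc2)cc1)c1c(O)cc(OCc2ccccc2)cc1OCc1ccccc1 | intermediate
4 | racemic 5,7-bis(benzyloxy)-2-[4-(benzyloxy)phenyl]chroman-4-one (enantiomers interconvert) | O=C1CC(c2ccc(OCc3ccccc3)cc2)Oc2cc(OCc3ccccc3)cc(OCc3ccccc3)c21 | intermediate
5 | (2S,4S)-5,7-bis(benzyloxy)-2-[4-(benzyloxy)phenyl]chroman-4-ol | O[C@H]1C[C@@H](c2ccc(OCc3ccccc3)cc2)Oc2cc(OCc3ccccc3)cc(OCc3ccccc3)c21 | intermediate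
6 | (2S)-5,7-bis(benzyloxy)-2-[4-(benzyloxy)phenyl]-2H-chromene | C1=C[C@@H](c2ccc(OCc3ccccc3)cc2)Oc2cc(OCc3ccccc3)cc(OCc3ccccc3)c12 | intermediate
7 | (2R,3S,4R)-3-bromo-5,7-bis(benzyloxy)-2-[4-(benzyloxy)phenyl]chroman-4-ol | O[C@H]1[C@H](Br)[C@@H](c2ccc(OCc3ccccc3)cc2)Oc2cc(OCc3ccccc3)cc(OCc3ccccc3)c21 | intermediate
8 | (2R,3S,4R)-3,8-dibromo-5,7-bis(benzyloxy)-2-[4-(benzyloxy)phenyl]chroman-4-ol | O[C@H]1[C@H](Br)[C@@H](c2ccc(OCc3ccccc3)cc2)Oc2c(Br)c(OCc3ccccc3)cc(OCc3ccccc3)c21 | intermediate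
9 | (2R,3S,4R)-3,6,8-tribromo-5,7-bis(benzyloxy)-2-[4-(benzyloxy)phenyl]chroman-4-ol | O[C@H]1[C@H](Br)[C@@H](c2ccc(OCc3ccccc3)cc2)Oc2c(Br)c(OCc3ccccc3)c(Br)c(OCc3ccccc3)c21 | intermediate
10 | (2R,3R,4R)-6,8-dibromo-5,7-bis(benzyloxy)-2-[4-(benzyloxy)phenyl]-3,4-epoxychroman (epoxide cis to the 2-aryl group) | [C@H]1(c2ccc(OCc3ccccc3)cc2)Oc2c(Br)c(OCc3ccccc3)c(Br)c(OCc3ccccc3)c2[C@H]2O[C@@H]12 | intermediate
11 | (2R,3R,4S)-6,8-dibromo-5,7-bis(benzyloxy)-2-[4-(benzyloxy)phenyl]-4-methoxychroman-3-ol | CO[C@@H]1[C@@H](O)[C@@H](c2ccc(OCc3ccccc3)cc2)Oc2c(Br)c(OCc3ccccc3)c(Br)c(OCc3ccccc3)c21 | intermediate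
12 | (−)-epigallocatechin, (2R,3R)-2-(3,4,5-trihydroxyphenyl)chroman-3,5,7-triol | O[C@@H]1Cc2c(O)cc(O)cc2O[C@@H]1c1cc(O)c(O)c(O)c1 | starting material
13 | (2R,3R)-2-(7-hydroxy-2,2-diphenyl-1,3-benzodioxol-5-yl)chroman-3,5,7-triol | O[C@@H]1Cc2c(O)cc(O)cc2O[C@@H]1c1cc(O)c2OC(c3ccccc3)(c3ccccc3)Oc2c1 | intermediate
14 | (2R,3R)-5,7-bis(benzyloxy)-2-[7-(benzyloxy)-2,2-diphenyl-1,3-benzodioxol-5-yl]chroman-3-ol | O[C@@H]1Cc2c(OCc3ccccc3)cc(OCc3ccccc3)cc2O[C@@H]1c1cc(OCc2ccccc2)c2OC(c3ccccc3)(c3ccccc3)Oc2c1 | intermediate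
15 | (2R,3R)-8-bromo-5,7-bis(benzyloxy)-2-[7-(benzyloxy)-2,2-diphenyl-1,3-benzodioxol-5-yl]chroman-3-ol | O[C@@H]1Cc2c(OCc3ccccc3)cc(OCc3ccccc3)c(Br)c2O[C@@H]1c1cc(OCc2ccccc2)c2OC(c3ccccc3)(c3ccccc3)Oc2c1 | intermediate
16 | (2R,3R)-8-bromo-5,7-bis(benzyloxy)-2-[3-(benzyloxy)-4,5-dihydroxyphenyl]chroman-3-ol | O[C@@H]1Cc2c(OCc3ccccc3)cc(OCc3ccccc3)c(Br)c2O[C@@H]1c1cc(O)c(O)c(OCc2ccccc2)c1 | intermediate
17 | 3,4,5-tris(benzyloxy)benzoic acid | O=C(O)c1cc(OCc2ccccc2)c(OCc2ccccc2)c(OCc2ccccc2)c1 | starting material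
18 | 8-bromo-5,7,5'-tri-O-benzyl-(−)-epigallocatechin 3,3'-bis-O-[3,4,5-tris(benzyloxy)benzoate] | O=C(O[C@@H]1Cc2c(OCc3ccccc3)cc(OCc3ccccc3)c(Br)c2O[C@@H]1c1cc(OC(=O)c2cc(OCc3ccccc3)c(OCc3ccccc3)c(OCc3ccccc3)c2)c(O)c(OCc2ccccc2)c1)c1cc(OCc2ccccc2)c(OCc2ccccc2)c(OCc2ccccc2)c1 | intermediate
19 | perbenzylated tribromo dimer, upper unit 2α-aryl-3α-OH-4β-aryl, linked C4(upper)–C6(lower) | O=C(Oc1cc([C@H]2Oc3c(Br)c(OCc4ccccc4)c([C@H]4c5c(OCc6ccccc6)c(Br)c(OCc6ccccc6)c(Br)c5O[C@H](c5ccc(OCc6ccccc6)cc5)[C@@H]4O)c(OCc4ccccc4)c3C[C@H]2OC(=O)c2cc(OCc3ccccc3)c(OCc3ccccc3)c(OCc3ccccc3)c2)cc(OCc2ccccc2)c1O)c1cc(OCc2ccccc2)c(OCc2ccccc2)c(OCc2ccccc2)c1 | intermediate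
20 | (−)-epiafzelechin-(4β→6)-(−)-epigallocatechin 3,3'-di-O-gallate | O=C(Oc1cc([C@H]2Oc3cc(O)c([C@H]4c5c(O)cc(O)cc5O[C@H](c5ccc(O)cc5)[C@@H]4O)c(O)c3C[C@H]2OC(=O)c2cc(O)c(O)c(O)c2)cc(O)c1O)c1cc(O)c(O)c(O)c1 | target

**Totals**
Total steps: 12 (steps 1–5 upper unit, 6–10 lower unit, 11 coupling, 12 deprotection).
Longest linear sequence: 7 steps (1–5, 11, 12, or equally 6–10, 11, 12).

**Three steps most likely to fail**

Step 2 (one-flask ring closure with dynamic kinetic resolution). The electron-rich, peri-substituted ketone may reduce slowly, and the chalcone may be reduced at the C=C bond before it cyclises. Fallback, setting out from 3 and coming back at 5: cyclise 3 with NaOAc in refluxing EtOH and isolate racemic flavanone 4; reduce it with NaBH4 (MeOH/THF, 0 °C) to racemic 2,4-cis-flavan-4-ol F1; resolve this by lipase-catalysed acylation (Amano lipase PS, vinyl acetate, MTBE, 35 °C), which esterifies the (4R)-enantiomer to (2R,4R)-acetate F2 and leaves (2S,4S)-alcohol 5 (at most 50 %).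

Step 10 (double galloylation with one catechol OH left free). Over-acylation at 4'-OH or a 3'/4' mixture is possible. Fallback, setting out from 15 and coming back at 18: esterify only the 3-OH of 15 with 17 (DCC, DMAP) while the ketal still masks the B-ring, giving 3-O-galloyl ketal F3; hydrolyse the ketal (AcOH/H2O, 90 °C) to 3-O-galloyl catechol F4; then acylate with exactly 1.0 equiv of 17 (DCC, cat. DMAP, −20 °C), separating any 4'-ester and re-equilibrating it with DMAP, to reach 18.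

Step 11 (attack by the hindered, bromine-capped C6 between two benzyloxy groups). The cation may instead rearrange to the flavan-3-one or be quenched. Fallback, setting out from 18 and 11 and coming back at 20: hydrogenolyse 18 (H2, Pd(OH)2/C, NaOAc) to free (−)-epigallocatechin 3,3'-di-O-gallate F5, whose unprotected A-ring is much more nucleophilic and unhindered at C6; condense F5 (3 equiv) with 11 (TMSOTf, THF/CH2Cl2, −20 °C) and separate the 4→6 adduct F6 from its 4→8 regioisomer by reversed-phase chromatography; hydrogenolyse F6 (H2, Pd(OH)2/C, NaOAc) to 20.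

**Further compounds**
F1 | step 2 | racemic 2,4-cis-5,7-bis(benzyloxy)-2-[4-(benzyloxy)phenyl]chroman-4-ol | O[C@H]1C[C@@H](c2ccc(OCc3ccccc3)cc2)Oc2cc(OCc3ccccc3)cc(OCc3ccccc3)c21.O[C@@H]1C[C@H](c2ccc(OCc3ccccc3)cc2)Oc2cc(OCc3ccccc3)cc(OCc3ccccc3)c21
F2 | step 2 | (2R,4R)-5,7-bis(benzyloxy)-2-[4-(benzyloxy)phenyl]chroman-4-yl acetate | CC(=O)O[C@@H]1C[C@H](c2ccc(OCc3ccccc3)cc2)Oc2cc(OCc3ccccc3)cc(OCc3ccccc3)c21
F3 | step 10 | 8-bromo-5,7,5'-tri-O-benzyl-3',4'-O-(diphenylmethylene)-(−)-epigallocatechin 3-O-[3,4,5-tris(benzyloxy)benzoate] | O=C(O[C@@H]1Cc2c(OCc3ccccc3)cc(OCc3ccccc3)c(Br)c2O[C@@H]1c1cc(OCc2ccccc2)c2OC(c3ccccc3)(c3ccccc3)Oc2c1)c1cc(OCc2ccccc2)c(OCc2ccccc2)c(OCc2ccccc2)c1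
F4 | step 10 | 8-bromo-5,7,5'-tri-O-benzyl-(−)-epigallocatechin 3-O-[3,4,5-tris(benzyloxy)benzoate] (3',4'-catechol free) | O=C(O[C@@H]1Cc2c(OCc3ccccc3)cc(OCc3ccccc3)c(Br)c2O[C@@H]1c1cc(O)c(O)c(OCc2ccccc2)c1)c1cc(OCc2ccccc2)c(OCc2ccccc2)c(OCc2ccccc2)c1
F5 | step 11 | (−)-epigallocatechin 3,3'-di-O-gallate | O=C(O[C@@H]1Cc2c(O)cc(O)cc2O[C@@H]1c1cc(OC(=O)c2cc(O)c(O)c(O)c2)c(O)c(O)c1)c1cc(O)c(O)c(O)c1
F6 | step 11 | 6,8-dibromo-5,7,4'-tri-O-benzyl-epiafzelechin-(4β→6)-(−)-epigallocatechin 3,3'-di-O-gallate | O=C(Oc1cc([C@H]2Oc3cc(O)c([C@H]4c5c(OCc6ccccc6)c(Br)c(OCc6ccccc6)c(Br)c5O[C@H](c5ccc(OCc6ccccc6)cc5)[C@@H]4O)c(O)c3C[C@H]2OC(=O)c2cc(O)c(O)c(O)c2)cc(O)c1O)c1cc(O)c(O)c(O)c1
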